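## Retrosynthetic overview

1. Xestin A ⇐ lipase resolution of the racemic cis ketal 16 ⇐ one-pot aerobic ring expansion and peroxyketalisation of cyclobutenol 14 with O2 and MeOH (three components).
2. Enabling feature: in 14 the four carbons of the dioxine, C(OH)(alkyl)–CH=CH–CH(CH2CO2Me), are already joined as a cyclobut-2-en-1-ol. The strained ring σ-bond between the carbinol carbon and the CH(CH2CO2Me) carbon is the bond into which O–O is inserted, and the cis C=C is already endocyclic.
3. 14 ⇐ Grignard reagent from dienyl bromide 7 + 4-substituted cyclobutenone 12, itself from a keteniminium–acetylene [2+2] cycloaddition.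
4. 7 ⇐ copper-catalysed coupling of a C12 Grignard reagent with sorbyl acetate.
5. Ring order: cyclobutene (step 6), then 1,2-dioxine by four-to-six ring expansion (step 8). The ketal centre is set thermodynamically in step 8; the ring CH centre is formed racemic and selected in step 9.

Key step: step 8

In step 9 whichever lipase hydrolyses the (3S,6S) ester faster is taken; enantiopreference on this substrate cannot be predicted by rule. Racemates are written as the two enantiomers joined by a dot.

## Route

Step 1
Reactants: 1 12-bromododecan-1-ol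
Product: 2 (12-bromododecyloxy)(tert-butyl)dimethylsilane
Conditions: TBSCl, imidazole, CH2Cl2, 23 °C
Reagents that add atoms: tert-butyldimethylsilyl chloride, CC(C)(C)[Si](C)(C)Cl
Why: Standard silylation of a primary alcohol masks the OH for Grignard formation.

Step 2
Reactants: 2 (12-bromododecyloxy)(tert-butyl)dimethylsilane; 3 (2E,4E)-hexa-2,4-dien-1-yl acetate (sorbyl acetate)
Product: 5 tert-butyl(dimethyl)[(14E,16E)-octadeca-14,16-dien-1-yloxy]silane, via Grignard reagent 4 (not isolated)
Conditions: Mg, THF, 50 °C; then 3, Li2CuCl4 (3 mol %), THF, −20 → 0 °C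
Reagents that add atoms: none
Why: Copper-catalysed cross-coupling of an alkyl Grignard reagent with a primary allylic acetate should proceed by α-substitution and keep the (E,E)-diene geometry, as in dienyl pheromone syntheses.

Step 3
Reactants: 5 tert-butyl(dimethyl)[(14E,16E)-octadeca-14,16-dien-1-yloxy]silane
Product: 6 (14E,16E)-octadeca-14,16-dien-1-ol
Conditions: CSA (cat.), MeOH, 23 °C
Reagents that add atoms: none
Why: Acid-catalysed methanolysis of a primary silyl ether, to which the isolated conjugated diene should be inert.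

Step 4
Reactants: 6 (14E,16E)-octadeca-14,16-dien-1-ol
Product: 7 (2E,4E)-18-bromooctadeca-2,4-diene
Conditions: CBr4, PPh3, CH2Cl2, 0 °C
Reagents that add atoms: carbon tetrabromide, BrC(Br)(Br)Br
Why: Appel reaction of a primary alcohol under neutral conditions that leave the diene untouched.

Step 5
Reactants: 8 methyl 4-chloro-4-oxobutanoate
Product: 9 methyl 4-(dimethylamino)-4-oxobutanoate
Conditions: Me2NH (2 M in THF), Et3N, CH2Cl2, 0 °C
Reagents that add atoms: dimethylamine, CNC
Why: Acylation of a secondary amine by an acid chloride, which should spare the methyl ester at 0 °C.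

Step 6
Reactants: 9 methyl 4-(dimethylamino)-4-oxobutanoate
Product: 12 methyl 2-(2-oxocyclobut-3-en-1-yl)acetate (racemic), via keteniminium triflate 10 (not isolated), via cyclobuteniminium triflate 11 (not isolated)
Conditions: Tf2O, 2,4,6-collidine, HC≡CH (1 atm), ClCH2CH2Cl, −20 → 40 °C; then H2O
Reagents that add atoms: acetylene, C#C; water, O
Why: Keteniminium–alkyne [2+2] cycloaddition: amide activation gives the aldo-keteniminium salt, which should add to acetylene without regiochemical ambiguity, and hydrolysis of the cyclobuteniminium salt gives the 4-substituted cyclobutenone, whose racemic stereocentre is of no consequence.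

Step 7
Reactants: 7 (2E,4E)-18-bromooctadeca-2,4-diene; 12 methyl 2-(2-oxocyclobut-3-en-1-yl)acetate
Product: 14 methyl 2-{2-hydroxy-2-[(14E,16E)-octadeca-14,16-dien-1-yl]cyclobut-3-en-1-yl}acetate (both carbinol epimers, racemic), via Grignard reagent 13 (not isolated)
Conditions: Mg, THF, 40 °C; then 12, THF, −78 °C; AcOH quench at −78 °C
Reagents that add atoms: none
Why: 1,2-Addition of a primary alkyl Grignard reagent to the strained cyclobutenone carbonyl should outpace attack on the methyl ester at −78 °C, the cold acidic quench forestalls oxy-anion-accelerated ring opening and lactonisation, and the carbinol configuration is irrelevant because both epimers converge in step 8.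

Step 8
Reactants: 14 methyl 2-{2-hydroxy-2-[(14E,16E)-octadeca-14,16-dien-1-yl]cyclobut-3-en-1-yl}acetate
Product: 16 rac-methyl 2-{(3R*,6R*)-6-methoxy-6-[(14E,16E)-octadeca-14,16-dien-1-yl]-3,6-dihydro-1,2-dioxin-3-yl}acetate (OMe and CH2CO2Me cis), via dioxinol 15 (not isolated)
Conditions: Co(acac)2 (20 mol %), O2 (1 atm), PhMe, 40 °C; then MeOH, CSA (10 mol %), 4 Å MS, 0 → 23 °C
Reagents that add atoms: dioxygen, O=O; methanol, CO
Why: Proposed new method: Co(II)/O2 converts the tertiary cyclobutenol into its alkoxyl radical, β-scission of the strained ring bond between the carbinol carbon and the CH(CH2CO2Me) carbon (the other scission would give a vinyl radical) gives a Z-configured keto-allyl radical, O2 adds at the CH terminus, Co(II) reduces the peroxyl, and the hydroperoxide closes on the new ketone (6-exo-trig; the four-membered carbocycle becomes the six-membered ring by insertion of O–O) to dioxinol 15. The closest known reaction type is the Co(acac)2/O2 oxidative ring expansion of cyclobutanols to 1,2-dioxan-3-ols and of cyclopropanols to 1,2-dioxolan-3-ols; new here are the cyclobut-2-enol, the allylic radical and the ring alkene. The ring C=C is never broken and rotation of the allyl radical should be slower than O2 capture, so the cis geometry needed for closure is kept; capture at the carbon α to the ketone should be reversible, whereas capture at the CH terminus gives the conjugated enone and is drained by cyclisation. The ring CH stereocentre is formed without control (racemic), and both carbinol epimers of 14 converge on the same radical. In acidic MeOH the hemiketal ionises to the cyclic peroxycarbenium ion and MeOH adds reversibly, so the ketal centre is set under thermodynamic control with pseudoaxial (anomeric) OMe and pseudoequatorial CH2CO2Me and alkyl chain, which is the cis relation of the target; the trans ketal epimer is separated and resubmitted to CSA/MeOH. The step needs the alkoxyl radical to react at the cyclobutene and not at the side-chain diene, which fast β-scission and fast reduction of the peroxyl radical by Co(II) at low substrate concentration should secure.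

Step 9
Reactants: 16 rac-methyl 2-{(3R*,6R*)-6-methoxy-6-[(14E,16E)-octadeca-14,16-dien-1-yl]-3,6-dihydro-1,2-dioxin-3-yl}acetate
Product: 17 xestin A, methyl 2-{(3R,6R)-6-methoxy-6-[(14E,16E)-octadeca-14,16-dien-1-yl]-3,6-dihydro-1,2-dioxin-3-yl}acetate
Conditions: a lipase (immobilised) taken from a screening panel to leave the (3R,6R) ester, phosphate buffer pH 7.2/MTBE, 30 °C, run past half conversion; acid removed by NaHCO3 extraction
Reagents that add atoms: none
Why: Lipase-catalysed kinetic resolution by enantiomer-differentiating ester hydrolysis, a reaction type known for esters with a β-oxygenated stereocentre, should leave the (3R,6R) ester, whose enantiomeric purity rises with conversion; the enzyme reads the ring CH stereocentre β to the acyl carbon, and the neutral buffer leaves the ketal centre untouched.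

## Compound list

1 | 12-bromododecan-1-ol | OCCCCCCCCCCCCBr | starting material
2 | (12-bromododecyloxy)(tert-butyl)dimethylsilane | CC(C)(C)[Si](C)(C)OCCCCCCCCCCCCBr | intermediate
3 | (2E,4E)-hexa-2,4-dien-1-yl acetate | C/C=C/C=C/COC(C)=O | starting material
4 | [12-(tert-butyldimethylsilyloxy)dodecyl]magnesium bromide | CC(C)(C)[Si](C)(C)OCCCCCCCCCCCC[Mg]Br | intermediate
5 | tert-butyl(dimethyl)[(14E,16E)-octadeca-14,16-dien-1-yloxy]silane | C/C=C/C=C/CCCCCCCCCCCCCO[Si](C)(C)C(C)(C)C | intermediate
6 | (14E,16E)-octadeca-14,16-dien-1-ol | C/C=C/C=C/CCCCCCCCCCCCCO | intermediate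
7 | (2E,4E)-18-bromooctadeca-2,4-diene | C/C=C/C=C/CCCCCCCCCCCCCBr | intermediate
8 | methyl 4-chloro-4-oxobutanoate | COC(=O)CCC(Cl)=O | starting material
9 | methyl 4-(dimethylamino)-4-oxobutanoate | COC(=O)CCC(=O)N(C)C | intermediate
10 | N-(4-methoxy-4-oxobut-1-en-1-ylidene)-N-methylmethanaminium triflate (keteniminium salt) | COC(=O)CC=C=[N+](C)C.[O-]S(=O)(=O)C(F)(F)F | intermediate
11 | N-[4-(2-methoxy-2-oxoethyl)cyclobut-2-en-1-ylidene]-N-methylmethanaminium triflate (racemic) | COC(=O)CC1C=CC1=[N+](C)C.[O-]S(=O)(=O)C(F)(F)F | intermediate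
12 | methyl 2-(2-oxocyclobut-3-en-1-yl)acetate (racemic) | COC(=O)CC1C=CC1=O | intermediate
13 | [(14E,16E)-octadeca-14,16-dien-1-yl]magnesium bromide | C/C=C/C=C/CCCCCCCCCCCCC[Mg]Br | intermediate
14 | methyl 2-{2-hydroxy-2-[(14E,16E)-octadeca-14,16-dien-1-yl]cyclobut-3-en-1-yl}acetate (both carbinol epimers, racemic) | C/C=C/C=C/CCCCCCCCCCCCCC1(O)C=CC1CC(=O)OC | intermediate
15 | methyl 2-{6-hydroxy-6-[(14E,16E)-octadeca-14,16-dien-1-yl]-3,6-dihydro-1,2-dioxin-3-yl}acetate (hemiketal epimers, racemic) | C/C=C/C=C/CCCCCCCCCCCCCC1(O)C=CC(CC(=O)OC)OO1 | intermediate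
16 | rac-methyl 2-{(3R*,6R*)-6-methoxy-6-[(14E,16E)-octadeca-14,16-dien-1-yl]-3,6-dihydro-1,2-dioxin-3-yl}acetate (racemate, OMe and CH2CO2Me cis) | C/C=C/C=C/CCCCCCCCCCCCC[C@]1(OC)C=C[C@@H](CC(=O)OC)OO1.C/C=C/C=C/CCCCCCCCCCCCC[C@@]1(OC)C=C[C@H](CC(=O)OC)OO1 | intermediate
17 | xestin A, methyl 2-{(3R,6R)-6-methoxy-6-[(14E,16E)-octadeca-14,16-dien-1-yl]-3,6-dihydro-1,2-dioxin-3-yl}acetate | C/C=C/C=C/CCCCCCCCCCCCC[C@]1(OC)C=C[C@@H](CC(=O)OC)OO1 | target

## Step count and risks

Total step count: 9. Longest linear sequence: 7 (steps 1, 2, 3, 4, 7, 8, 9).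

Steps most likely to fail:

Step 8 (proposed new method). What may go wrong: dioxygen capture at the carbon α to the nascent ketone or on the side-chain diene, loss of the cis geometry by rotation of the allyl radical before capture, or electrocyclic opening of the cyclobutenol before the alkoxyl radical forms. The fallback sets out from 14 and uses known chemistry. KH (THF, −78 → 0 °C) should trigger oxy-anion-accelerated conrotatory ring opening to the potassium dienolate F1. O-Silylation (TBSCl, −78 °C) should give methyl (3E,5E,20E,22E)-6-[(tert-butyldimethylsilyl)oxy]tetracosa-3,5,20,22-tetraenoate F2. [4+2] Cycloaddition of singlet oxygen (O2, tetraphenylporphyrin, hν, CH2Cl2, −78 °C) to this electron-rich 1-silyloxy-diene, which should react faster than the dialkyl diene of the side chain, should give methyl 2-{6-[(tert-butyldimethylsilyl)oxy]-6-[(14E,16E)-octadeca-14,16-dien-1-yl]-3,6-dihydro-1,2-dioxin-3-yl}acetate F3. CSA in MeOH then exchanges the silyloxy group for OMe under the same thermodynamic control, and the route is rejoined at 16.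

Step 9. What may go wrong: poor discrimination of a stereocentre β to the acyl carbon, or slow turnover of the very lipophilic ester. The fallback sets out from 16 and is a covalent resolution. Saponification (LiOH, THF/H2O, 0 °C, then dilute HCl) should give the racemic 2-{(3R*,6R*)-6-methoxy-6-[(14E,16E)-octadeca-14,16-dien-1-yl]-3,6-dihydro-1,2-dioxin-3-yl}acetic acid F4. Coupling with (S)-4-benzyl-1,3-thiazolidine-2-thione (EDC, DMAP, CH2Cl2) should give the diastereomeric N-acyl thiazolidinethiones, the (3R,6R) imide F5 and the (3S,6S) imide F6, to be separated on silica. Methanolysis of F5 (MeOH, imidazole, 23 °C) comes back to the route at 17.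

Step 6. What may go wrong: interception of the activated amide or the keteniminium ion by the ester carbonyl, oligomerisation of the keteniminium salt at low acetylene concentration, or polymerisation of the cyclobutenone during hydrolysis. The fallback sets out from 8. Dehydrochlorination with Et3N in the presence of ethoxyacetylene (Et2O, 0 → 23 °C) should give, through methyl 4-oxobut-3-enoate (the ketene) F7, the [2+2] adduct methyl 2-(2-ethoxy-4-oxocyclobut-2-en-1-yl)acetate F8. Luche reduction (NaBH4, CeCl3, MeOH, −40 °C) should give methyl 2-(2-ethoxy-4-hydroxycyclobut-2-en-1-yl)acetate F9. Dilute aqueous acid then effects enol-ether hydrolysis with allylic transposition (Stork–Danheiser type), and the route is rejoined at 12.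

Further compounds
F1 | step 8 | potassium (1E,3E)-6-methoxy-6-oxo-1-[(14E,16E)-octadeca-14,16-dien-1-yl]hexa-1,3-dien-1-olate | C/C=C/C=C/CCCCCCCCCCCCC/C([O-])=C\C=C\CC(=O)OC.[K+]
F2 | step 8 | methyl (3E,5E,20E,22E)-6-[(tert-butyldimethylsilyl)oxy]tetracosa-3,5,20,22-tetraenoate | C/C=C/C=C/CCCCCCCCCCCCC/C(O[Si](C)(C)C(C)(C)C)=C\C=C\CC(=O)OC
F3 | step 8 | methyl 2-{6-[(tert-butyldimethylsilyl)oxy]-6-[(14E,16E)-octadeca-14,16-dien-1-yl]-3,6-dihydro-1,2-dioxin-3-yl}acetate (ketal epimers, racemic) | C/C=C/C=C/CCCCCCCCCCCCCC1(O[Si](C)(C)C(C)(C)C)C=CC(CC(=O)OC)OO1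
F4 | step 9 | rac-2-{(3R*,6R*)-6-methoxy-6-[(14E,16E)-octadeca-14,16-dien-1-yl]-3,6-dihydro-1,2-dioxin-3-yl}acetic acid | C/C=C/C=C/CCCCCCCCCCCCC[C@]1(OC)C=C[C@@H](CC(=O)O)OO1.C/C=C/C=C/CCCCCCCCCCCCC[C@@]1(OC)C=C[C@H](CC(=O)O)OO1
F5 | step 9 | 1-[(4S)-4-benzyl-2-thioxo-1,3-thiazolidin-3-yl]-2-{(3R,6R)-6-methoxy-6-[(14E,16E)-octadeca-14,16-dien-1-yl]-3,6-dihydro-1,2-dioxin-3-yl}ethan-1-one | C/C=C/C=C/CCCCCCCCCCCCC[C@]1(OC)C=C[C@@H](CC(=O)N2[C@@H](Cc3ccccc3)CSC2=S)OO1
F6 | step 9 | 1-[(4S)-4-benzyl-2-thioxo-1,3-thiazolidin-3-yl]-2-{(3S,6S)-6-methoxy-6-[(14E,16E)-octadeca-14,16-dien-1-yl]-3,6-dihydro-1,2-dioxin-3-yl}ethan-1-one | C/C=C/C=C/CCCCCCCCCCCCC[C@@]1(OC)C=C[C@H](CC(=O)N2[C@@H](Cc3ccccc3)CSC2=S)OO1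
F7 | step 6 | methyl 4-oxobut-3-enoate (ketene) | COC(=O)CC=C=O
F8 | step 6 | methyl 2-(2-ethoxy-4-oxocyclobut-2-en-1-yl)acetate (racemic) | CCOC1=CC(=O)C1CC(=O)OC
F9 | step 6 | methyl 2-(2-ethoxy-4-hydroxycyclobut-2-en-1-yl)acetate (racemic, both epimers) | CCOC1=CC(O)C1CC(=O)OC
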